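Assumption: halimane numbering is used for atom labels (decalin C1–C10, chain C11–C15, C16 on C13, C17 on C8, C18/C19 on C4, C20 on C9). The SMILES is read as (5S,8R,9R,13R): H5, the C8 methyl and the C9 side chain lie on one face (called α) and the C9 methyl on the other (β); the ester-bearing glycerol carbon is not a stereocentre.

## Structural features

The target is the 2-glyceryl ester of a C20 halimane acid: an octalin (ring A: C1–C5 and C10; ring B: C5–C10) with a five-carbon acid chain (C11–C15) on C9. Ring A holds the gem-dimethyl carbon C4 and the trisubstituted alkene C1=C10, whose C10 is the ring-fusion carbon. Ring B holds three stereocentres: C5 (H), C8 (CH3) and the quaternary C9 (CH3 and chain); C8 and C9 are adjacent, and C5 is 1,3 to C9 across sp2 C10. The two vicinal methyls on C8 and C9 are trans, and the C8 methyl is cis to the side chain. C13 is an isolated stereocentre, β to the ester carbonyl and four bonds from C9, so it cannot be relayed from the ring and cannot epimerise. The fragile groups are the 2-monoacylglycerol (acyl shift to a primary hydroxyl under base, acid, heat or on silica) and the C1=C10 alkene (acid moves it to the tetrasubstituted C5=C10 position). The real difficulty is the quaternary C9, flanked by the C8 stereocentre and sp2 C10, in a fixed relation to C5, together with the exact position of the alkene. The key step exploits the fact that C9 is allylic to C1=C10: the unit C1=C10–C9 can arise by allylic transposition from a C1–O / C9=C10 isomer, and the bond made at C9 is chosen to be the one to the methyl carbon C20. A second feature fixes the starting material: ring B with C17 and the C4 gem-dimethyl carbon is a p-menthane skeleton, with C8 configured as in (R)-pulegone.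

## Logic of the disconnections

**23 to 19 and 21.** The C15–O ester bond and the two O–Si bonds are cut. The 2-acylglycerol is the most fragile part of 23 and is therefore made last, from 22. The gain is the separation into 19 and the symmetric 21, which comes in one step from 20. The demand is an esterification of a secondary alcohol without base and a desilylation that does not move the acyl group.

**19 to 18.** Only the ester alkyl group changes. C15 travels through the route as a methyl ester, which survives every step up to 18. The demand is a hydrolysis that leaves the C1=C10 alkene in place.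

**18 to 17 (key).** The C9–C20 bond is cut with allylic transposition, so that the C1=C10 alkene of 18 becomes the C9=C10 alkene and the C1–O bond of 17. In one sentence: the quaternary C9 and the C1=C10 alkene are made together by anti-SN2' methylation of 17, which already carries the whole side chain on a tetrasubstituted C9=C10 alkene. Cutting the methyl rather than the chain makes the incoming group the smallest possible nucleophile, and lets it enter anti to the leaving group and anti to the C8 methyl. The gain is that a quaternary stereocentre and a defined alkene position are traded for one secondary carbinol centre. The demand is γ-attack over α-attack and a 1α-configured ester.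

**17 to 16 to 15.** After removal of the picolinoyl group, the C1–C10 bond of ring A is cut into an alkenyl nucleophile at C10 and an aldehyde at C1. The bicycle becomes a monocyclic ring B compound with only C5, C8 and C13 as stereocentres. The demand is a ring closure that places the C1 oxygen on the α face, and an enol triflate of defined regiochemistry in 15.

**15 to 14 to 12.** The aldehyde of 15 is masked as the acetal in 14. The enol triflate of 14 (C10–O, C9=C10) is traced to the enolate formed by 1,4-reduction of 12. The regiochemistry of a tetrasubstituted enolate is thus fixed by the position of an alkene, not by a deprotonation.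

**12 to 10 to 8 and 3.** The C9=C11 bond is cut (aldol addition and elimination). This joins the ring B ketone 8 with the chain fragment 3, which carries C13. The demand is kinetic enolisation of 8 at the C9 methylene, attack on the aldehyde and not on the ester of 3, and no epimerisation at C5.

**8 to 4 and 5.** The C3–C4 bond is cut (1,4-addition to the isopropylidene ketone). Ring B, C17, C4 and both methyls on C4 all come from 4, with C8 bought. C5 is then set trans to the C8 methyl by equilibration. The demand is 1,4-addition to a β,β-disubstituted enone and a useful thermodynamic bias at C5.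

**3 to 2 to 1.** The aldehyde carbon C11 is the acid carbon of 1, reached by reduction and re-oxidation. C13 is bought with 1, whose ester arm becomes C14–C15.

## Other disconnections considered

**Alternative 1:** (the first that comes to mind) cut C9–C11 by deconjugative α-alkylation. The bicyclic enone A1 (C8 ketone, C9=C10 alkene) would be deprotonated at C1 to the heteroannular dienolate and alkylated at C9 with the side-chain iodide A3 to give the β,γ-unsaturated ketone A2. The C8 ketone would then be turned into the methyl group by methylenation and hydrogenation. The chosen plan is preferred on three grounds. The only stereocentre of A1 (C5) is 1,3 to C9 and separated from it by a planar carbon, so there is little basis for facial control in the alkylation. The C8 methyl would have to be set afterwards by hydrogenating an exocyclic alkene next to a quaternary centre in the presence of the C1=C10 alkene. A1 itself needs a ring annulation at the hindered α-carbon next to the gem-dimethyl group.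

**Alternative 2:** cut C9–C11 by a [3,3]-sigmatropic shift. The allylic alcohol A4 (C9 methyl on the C9=C10 alkene, 1α-hydroxyl) would undergo an orthoester Claisen rearrangement to the ester A5, with suprafacial delivery of C11 to C9. The stereochemical logic is as sound as in the chosen plan, and A4 is accessible by the same ring closure. The rearrangement, however, delivers only C11 and C12. C13–C15 and the C13 stereocentre would need at least five further steps (reduction, activation, an asymmetric conjugate addition or an auxiliary, and cleavage). In the chosen plan the complete chain with C13 arrives in one aldol step.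

**Alternative 3:** cut C5–C10 and C8–C9 by an intramolecular Diels–Alder reaction. The trienone A6 would close both rings and set C5, C8 and C9 at once, giving the decalone A7. The C1 ketone would then be converted into the C1=C10 alkene through an enol triflate. The trans relation between the C4 substituent on C5 and the methyl on C8 requires a (Z)-configured diene terminus. Such dienes reach the s-cis conformation with difficulty and tend to undergo 1,5-hydrogen shifts. The dienophile is a β,β-disubstituted enone that must form a quaternary carbon, and enolisation of the C1 ketone towards C10 rather than C2 is not assured. The chosen plan avoids all three problems.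

Key step: step 10

## Route

Step 1
Reactants: 1 (3R)-5-methoxy-3-methyl-5-oxopentanoic acid [methyl hydrogen (R)-3-methylglutarate]
Product: 2 methyl (3R)-5-hydroxy-3-methylpentanoate
Conditions: BH3·SMe2 (1.1 equiv), THF, −10 → 20 °C; MeOH quench; used at once
Reagents that add atoms: none
Why: Borane reduces the carboxylic acid chemoselectively in the presence of the methyl ester; the C3 stereocentre is not touched, and the hydroxy ester is kept cold and used directly so that it does not close to the δ-lactone.

Step 2
Reactants: 2 methyl (3R)-5-hydroxy-3-methylpentanoate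
Product: 3 methyl (3R)-3-methyl-5-oxopentanoate
Conditions: TEMPO (10 mol %), PhI(OAc)2 (1.1 equiv), CH2Cl2, 20 °C
Reagents that add atoms: none
Why: Oxoammonium (TEMPO) oxidation of a primary alcohol stops at the aldehyde under near-neutral conditions; the stereocentre is β to both carbonyl groups and cannot epimerise.

Step 3
Reactants: 4 (R)-(+)-pulegone [(5R)-5-methyl-2-(propan-2-ylidene)cyclohexan-1-one]; 5 [2-(1,3-dioxolan-2-yl)ethyl]magnesium bromide (commercial THF solution)
Product: 8 (2S,5R)-2-[4-(1,3-dioxolan-2-yl)-2-methylbutan-2-yl]-5-methylcyclohexan-1-one, via bromomagnesium enolate 6 (not isolated), via cis-ketone epimer 7 (not isolated)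
Conditions: CuBr·SMe2 (10 mol %), THF, −30 → 0 °C; H2O/NH4Cl work-up; crude in EtOH–H2O, KOH, reflux; chromatography, 7 resubmitted to the equilibration
Reagents that add atoms: none
Why: Copper-catalysed conjugate addition of a primary alkyl Grignard reagent to the isopropylidene ketone builds the quaternary C4 with its two methyl groups and attaches C1–C3 as a masked aldehyde. Protonation gives both C5 epimers, and base equilibration through the enolate should favour the trans-2,5-diequatorial ketone, so C5 is set under thermodynamic control from the C8 methyl bought with 4.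

Step 4
Reactants: 8 (2S,5R)-2-[4-(1,3-dioxolan-2-yl)-2-methylbutan-2-yl]-5-methylcyclohexan-1-one; 3 methyl (3R)-3-methyl-5-oxopentanoate
Product: 10 methyl (3R)-5-{(3S,6R)-3-[4-(1,3-dioxolan-2-yl)-2-methylbutan-2-yl]-6-methyl-2-oxocyclohexyl}-5-hydroxy-3-methylpentanoate as a mixture of epimers at the two new centres, via lithium enolate 9 (not isolated)
Conditions: LiN(i-Pr)2 (1.05 equiv, commercial solution), THF, −78 °C; 3 (1.2 equiv), −78 °C, 20 min; AcOH quench at −78 °C
Reagents that add atoms: none
Why: Kinetic deprotonation takes the proton of the unhindered α-methylene (the future C9) and not that of the methine next to the quaternary carbon, and the lithium enolate adds to the aldehyde much faster than to the ester (directed aldol addition). Both new stereocentres are erased in steps 5 and 6.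

Step 5
Reactants: 10 methyl (3R)-5-{(3S,6R)-3-[4-(1,3-dioxolan-2-yl)-2-methylbutan-2-yl]-6-methyl-2-oxocyclohexyl}-5-hydroxy-3-methylpentanoate
Product: 12 methyl (3R,5E)-5-{(3S,6R)-3-[4-(1,3-dioxolan-2-yl)-2-methylbutan-2-yl]-6-methyl-2-oxocyclohexylidene}-3-methylpentanoate, via mesylate 11 (not isolated)
Conditions: MsCl (1.5 equiv), Et3N (4 equiv), CH2Cl2, 0 °C; then DBU (1.2 equiv), 0 °C, 30 min
Reagents that add atoms: none
Why: Mesylation and E1cB elimination of the β-sulfonyloxy ketone complete the aldol condensation; the alkene geometry is of no consequence. Loss of the sulfonate after deprotonation at the accessible C9–H should be much faster than enolisation at the hindered C5 methine, which is why the base contact is kept short and cold.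

Step 6
Reactants: 12 methyl (3R,5E)-5-{(3S,6R)-3-[4-(1,3-dioxolan-2-yl)-2-methylbutan-2-yl]-6-methyl-2-oxocyclohexylidene}-3-methylpentanoate
Product: 14 methyl (3R)-5-{(3S,6R)-3-[4-(1,3-dioxolan-2-yl)-2-methylbutan-2-yl]-6-methyl-2-[(trifluoromethanesulfonyl)oxy]cyclohex-1-en-1-yl}-3-methylpentanoate, via lithium enolate 13 (not isolated)
Conditions: LiBH(s-Bu)3 (L-Selectride, 1.1 equiv), THF, −78 °C; then PhNTf2 (1.3 equiv), −78 → 0 °C
Reagents that add atoms: N-phenylbis(trifluoromethanesulfonimide) (PhNTf2), O=S(=O)(N(c1ccccc1)S(=O)(=O)C(F)(F)F)C(F)(F)F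
Why: Conjugate reduction with enolate trapping: the bulky borohydride should add hydride 1,4 to the s-cis alkylidene ketone, whose carbonyl is shielded by the neighbouring methine and its quaternary substituent. The tetrasubstituted enolate forms only on the C9 side and is fixed by O-triflation; ester and acetal are inert at −78 °C.

Step 7
Reactants: 14 methyl (3R)-5-{(3S,6R)-3-[4-(1,3-dioxolan-2-yl)-2-methylbutan-2-yl]-6-methyl-2-[(trifluoromethanesulfonyl)oxy]cyclohex-1-en-1-yl}-3-methylpentanoate
Product: 15 methyl (3R)-3-methyl-5-{(3S,6R)-6-methyl-3-(2-methyl-5-oxopentan-2-yl)-2-[(trifluoromethanesulfonyl)oxy]cyclohex-1-en-1-yl}pentanoate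
Conditions: 1 M HCl, THF, 20 °C
Reagents that add atoms: water, O
Why: Acid hydrolysis of the dioxolane frees the C1 aldehyde; enol triflates and methyl esters are stable to dilute aqueous acid at room temperature.

Step 8
Reactants: 15 methyl (3R)-3-methyl-5-{(3S,6R)-6-methyl-3-(2-methyl-5-oxopentan-2-yl)-2-[(trifluoromethanesulfonyl)oxy]cyclohex-1-en-1-yl}pentanoate
Product: 16 methyl (3R)-5-[(2R,4aS,8S)-8-hydroxy-2,5,5-trimethyl-2,3,4,4a,5,6,7,8-octahydronaphthalen-1-yl]-3-methylpentanoate
Conditions: CrCl2 (6 equiv), NiCl2 (5 mol %), degassed DMF, 0.01 M, 20 °C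
Reagents that add atoms: none
Why: Intramolecular Nozaki–Hiyama–Kishi reaction: zerovalent nickel inserts into the C–OTf bond, the alkenyl group passes to trivalent chromium and adds to the aldehyde, closing ring A as a six-membered ring with the C9=C10 alkene intact. In the chair-like transition state H5 is axial and the aldehyde oxygen should also take the axial position, away from the C11 methylene on C9 (allylic 1,3-strain), which places the new hydroxyl on the face of H5 (1α, 8S in the name). The ester does not react with the organochromium species.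

Step 9
Reactants: 16 methyl (3R)-5-[(2R,4aS,8S)-8-hydroxy-2,5,5-trimethyl-2,3,4,4a,5,6,7,8-octahydronaphthalen-1-yl]-3-methylpentanoate
Product: 17 (1S,4aS,7R)-8-[(3R)-5-methoxy-3-methyl-5-oxopentyl]-4,4,7-trimethyl-1,2,3,4,4a,5,6,7-octahydronaphthalen-1-yl pyridine-2-carboxylate
Conditions: pyridine-2-carboxylic acid (1.5 equiv), DCC (1.6 equiv), DMAP (0.2 equiv), CH2Cl2, 0 → 20 °C
Reagents that add atoms: pyridine-2-carboxylic acid, OC(=O)c1ccccn1
Why: Steglich esterification acylates the alcohol with retention at C1 under neutral conditions, which avoids ionisation of the allylic C–O bond.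

Step 10
Reactants: 17 (1S,4aS,7R)-8-[(3R)-5-methoxy-3-methyl-5-oxopentyl]-4,4,7-trimethyl-1,2,3,4,4a,5,6,7-octahydronaphthalen-1-yl pyridine-2-carboxylate
Product: 18 methyl (3R)-3-methyl-5-[(1R,2R,4aS)-1,2,5,5-tetramethyl-1,2,3,4,4a,5,6,7-octahydronaphthalen-1-yl]pentanoate
Conditions: MeMgBr (3.0 equiv), CuBr·SMe2 (1.5 equiv), THF, −78 °C (cuprate formed first); then 17, −78 → −20 °C
Reagents that add atoms: methylmagnesium bromide, C[Mg]Br
Why: Copper-mediated anti-SN2' allylic substitution: magnesium chelated by the pyridine nitrogen and the carbonyl oxygen makes the picolinoxy group a good leaving group, the methylcuprate Me2CuMgBr attacks C9 of the C9=C10 alkene on the face opposite to the C1–O bond (formally an oxidative addition to a σ-allyl species of trivalent copper), and reductive elimination forms the C9–C20 bond while the double bond moves to C1=C10. The closest known reaction type is the construction of quaternary carbons by anti-SN2' substitution of γ,γ-disubstituted allylic picolinates with RMgBr/CuBr·SMe2. No ring is closed. The only new stereocentre, C9, is controlled by C1 through 1,3-chirality transfer: the 1α C–O bond is axial on ring A and parallel to the π orbitals, so the methyl group must enter from the β face, which makes C20 β and leaves the side chain α (9R). That face is also the sterically favoured one, anti to the C8 methyl when it takes the pseudoaxial position that relieves allylic 1,2-strain with the C9 substituent, so substrate bias and stereospecificity point the same way. The step needs γ-attack over α-attack and substitution over elimination; the electron-poor chelating leaving group speeds up reductive elimination at C9 before the allylcopper can shift to C1, and methyl is the smallest transferable group. Because the alkene arises by allylic transposition it can only lie at C1=C10, so the C5=C10 isomer is excluded by the mechanism. The ester is spared because no free Grignard reagent is left once the 2:1 cuprate has formed at low temperature.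

Step 11
Reactants: 18 methyl (3R)-3-methyl-5-[(1R,2R,4aS)-1,2,5,5-tetramethyl-1,2,3,4,4a,5,6,7-octahydronaphthalen-1-yl]pentanoate
Product: 19 (3R)-3-methyl-5-[(1R,2R,4aS)-1,2,5,5-tetramethyl-1,2,3,4,4a,5,6,7-octahydronaphthalen-1-yl]pentanoic acid
Conditions: LiOH (5 equiv), THF/MeOH/H2O, 40 °C; cold 1 M HCl to pH 3, extraction
Reagents that add atoms: lithium hydroxide, [Li+].[OH-]
Why: Saponification of the unhindered methyl ester; no stereocentre is α to the carbonyl and the alkene is inert to base and to brief cold dilute acid.

Step 12
Reactants: 20 glycerol (propane-1,2,3-triol)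
Product: 21 1,3-bis[(tert-butyldimethylsilyl)oxy]propan-2-ol
Conditions: TBSCl (2.05 equiv), imidazole (4 equiv), CH2Cl2/DMF, 0 °C
Reagents that add atoms: tert-butyldimethylsilyl chloride, CC(C)(C)[Si](C)(C)Cl
Why: Silylation is much faster at the two primary hydroxyls than at the secondary one, which leaves the C2 hydroxyl free.

Step 13
Reactants: 19 (3R)-3-methyl-5-[(1R,2R,4aS)-1,2,5,5-tetramethyl-1,2,3,4,4a,5,6,7-octahydronaphthalen-1-yl]pentanoic acid; 21 1,3-bis[(tert-butyldimethylsilyl)oxy]propan-2-ol
Product: 22 1,3-bis[(tert-butyldimethylsilyl)oxy]propan-2-yl (3R)-3-methyl-5-[(1R,2R,4aS)-1,2,5,5-tetramethyl-1,2,3,4,4a,5,6,7-octahydronaphthalen-1-yl]pentanoate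
Conditions: DCC (1.3 equiv), DMAP (0.3 equiv), CH2Cl2, 20 °C
Reagents that add atoms: none
Why: Steglich esterification joins the unbranched carboxyl terminus to the secondary alcohol under neutral conditions; both partners lack acidic stereocentres.

Step 14
Reactants: 22 1,3-bis[(tert-butyldimethylsilyl)oxy]propan-2-yl (3R)-3-methyl-5-[(1R,2R,4aS)-1,2,5,5-tetramethyl-1,2,3,4,4a,5,6,7-octahydronaphthalen-1-yl]pentanoate
Product: 23 1,3-dihydroxypropan-2-yl (3R)-3-methyl-5-[(1R,2R,4aS)-1,2,5,5-tetramethyl-1,2,3,4,4a,5,6,7-octahydronaphthalen-1-yl]pentanoate (target, CNP0174907.2)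
Conditions: Et3N·3HF (10 equiv), THF, 0 → 20 °C; pH 7 buffer work-up; rapid cold chromatography on boric-acid-treated silica
Reagents that add atoms: none
Why: Fluoride cleaves the two primary Si–O bonds under weakly acidic, non-basic conditions, which should keep the acyl group on the secondary oxygen and leave the trisubstituted alkene in place.

## Compound list

1 | (3R)-5-methoxy-3-methyl-5-oxopentanoic acid | C[C@@H](CC(=O)OC)CC(=O)O | starting material
2 | methyl (3R)-5-hydroxy-3-methylpentanoate | C[C@@H](CC(=O)OC)CCO | intermediate
3 | methyl (3R)-3-methyl-5-oxopentanoate | C[C@@H](CC(=O)OC)CC=O | intermediate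
4 | (R)-(+)-pulegone, (5R)-5-methyl-2-(propan-2-ylidene)cyclohexan-1-one | C[C@@H]1CCC(=C(C)C)C(=O)C1 | starting material
5 | [2-(1,3-dioxolan-2-yl)ethyl]magnesium bromide | Br[Mg]CCC1OCCO1 | starting material
6 | bromomagnesium (5R)-2-[4-(1,3-dioxolan-2-yl)-2-methylbutan-2-yl]-5-methylcyclohex-1-en-1-olate | C[C@@H]1CCC(C(C)(C)CCC2OCCO2)=C(O[Mg]Br)C1 | intermediate
7 | (2R,5R)-2-[4-(1,3-dioxolan-2-yl)-2-methylbutan-2-yl]-5-methylcyclohexan-1-one (cis epimer) | C[C@@H]1CC[C@H](C(C)(C)CCC2OCCO2)C(=O)C1 | intermediate
8 | (2S,5R)-2-[4-(1,3-dioxolan-2-yl)-2-methylbutan-2-yl]-5-methylcyclohexan-1-one | C[C@@H]1CC[C@@H](C(C)(C)CCC2OCCO2)C(=O)C1 | intermediate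
9 | lithium (3R,6S)-6-[4-(1,3-dioxolan-2-yl)-2-methylbutan-2-yl]-3-methylcyclohex-1-en-1-olate | C[C@@H]1CC[C@@H](C(C)(C)CCC2OCCO2)C(O[Li])=C1 | intermediate
10 | methyl (3R)-5-{(3S,6R)-3-[4-(1,3-dioxolan-2-yl)-2-methylbutan-2-yl]-6-methyl-2-oxocyclohexyl}-5-hydroxy-3-methylpentanoate (epimer mixture at ring C1 and chain C5) | C[C@@H]1CC[C@@H](C(C)(C)CCC2OCCO2)C(=O)C1C(O)C[C@@H](C)CC(=O)OC | intermediate
11 | methyl (3R)-5-{(3S,6R)-3-[4-(1,3-dioxolan-2-yl)-2-methylbutan-2-yl]-6-methyl-2-oxocyclohexyl}-5-[(methanesulfonyl)oxy]-3-methylpentanoate (epimer mixture) | C[C@@H]1CC[C@@H](C(C)(C)CCC2OCCO2)C(=O)C1C(OS(C)(=O)=O)C[C@@H](C)CC(=O)OC | intermediate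
12 | methyl (3R,5E)-5-{(3S,6R)-3-[4-(1,3-dioxolan-2-yl)-2-methylbutan-2-yl]-6-methyl-2-oxocyclohexylidene}-3-methylpentanoate | C[C@@H]1CC[C@@H](C(C)(C)CCC2OCCO2)C(=O)/C1=C/C[C@@H](C)CC(=O)OC | intermediate
13 | lithium (3R,6S)-6-[4-(1,3-dioxolan-2-yl)-2-methylbutan-2-yl]-2-[(3R)-5-methoxy-3-methyl-5-oxopentyl]-3-methylcyclohex-1-en-1-olate | C[C@@H]1CC[C@@H](C(C)(C)CCC2OCCO2)C(O[Li])=C1CC[C@@H](C)CC(=O)OC | intermediate
14 | methyl (3R)-5-{(3S,6R)-3-[4-(1,3-dioxolan-2-yl)-2-methylbutan-2-yl]-6-methyl-2-[(trifluoromethanesulfonyl)oxy]cyclohex-1-en-1-yl}-3-methylpentanoate | C[C@@H]1CC[C@@H](C(C)(C)CCC2OCCO2)C(OS(=O)(=O)C(F)(F)F)=C1CC[C@@H](C)CC(=O)OC | intermediate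
15 | methyl (3R)-3-methyl-5-{(3S,6R)-6-methyl-3-(2-methyl-5-oxopentan-2-yl)-2-[(trifluoromethanesulfonyl)oxy]cyclohex-1-en-1-yl}pentanoate | C[C@@H]1CC[C@@H](C(C)(C)CCC=O)C(OS(=O)(=O)C(F)(F)F)=C1CC[C@@H](C)CC(=O)OC | intermediate
16 | methyl (3R)-5-[(2R,4aS,8S)-8-hydroxy-2,5,5-trimethyl-2,3,4,4a,5,6,7,8-octahydronaphthalen-1-yl]-3-methylpentanoate | C[C@@H]1CC[C@H]2C(C)(C)CC[C@H](O)C2=C1CC[C@@H](C)CC(=O)OC | intermediate
17 | (1S,4aS,7R)-8-[(3R)-5-methoxy-3-methyl-5-oxopentyl]-4,4,7-trimethyl-1,2,3,4,4a,5,6,7-octahydronaphthalen-1-yl pyridine-2-carboxylate | C[C@@H]1CC[C@H]2C(C)(C)CC[C@H](OC(=O)c3ccccn3)C2=C1CC[C@@H](C)CC(=O)OC | intermediate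
18 | methyl (3R)-3-methyl-5-[(1R,2R,4aS)-1,2,5,5-tetramethyl-1,2,3,4,4a,5,6,7-octahydronaphthalen-1-yl]pentanoate | C[C@@H]1CC[C@H]2C(C)(C)CCC=C2[C@]1(C)CC[C@@H](C)CC(=O)OC | intermediate
19 | (3R)-3-methyl-5-[(1R,2R,4aS)-1,2,5,5-tetramethyl-1,2,3,4,4a,5,6,7-octahydronaphthalen-1-yl]pentanoic acid | C[C@@H]1CC[C@H]2C(C)(C)CCC=C2[C@]1(C)CC[C@@H](C)CC(=O)O | intermediate
20 | glycerol (propane-1,2,3-triol) | OCC(O)CO | starting material
21 | 1,3-bis[(tert-butyldimethylsilyl)oxy]propan-2-ol | CC(C)(C)[Si](C)(C)OCC(O)CO[Si](C)(C)C(C)(C)C | intermediate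
22 | 1,3-bis[(tert-butyldimethylsilyl)oxy]propan-2-yl (3R)-3-methyl-5-[(1R,2R,4aS)-1,2,5,5-tetramethyl-1,2,3,4,4a,5,6,7-octahydronaphthalen-1-yl]pentanoate | C[C@@H]1CC[C@H]2C(C)(C)CCC=C2[C@]1(C)CC[C@@H](C)CC(=O)OC(CO[Si](C)(C)C(C)(C)C)CO[Si](C)(C)C(C)(C)C | intermediate
23 | 1,3-dihydroxypropan-2-yl (3R)-3-methyl-5-[(1R,2R,4aS)-1,2,5,5-tetramethyl-1,2,3,4,4a,5,6,7-octahydronaphthalen-1-yl]pentanoate | C[C@@H]1CC[C@H]2C(C)(C)CCC=C2[C@]1(C)CC[C@@H](C)CC(=O)OC(CO)CO | target

## Step count and least certain steps

Total step count: 14. Longest linear sequence: 12 steps (1 → 2 → 3, then steps 4–11, 13 and 14 to 23); counted from 4 it is 11 steps.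

**Step 10 (key step).** The most likely failure is loss of regioselectivity: reductive elimination at the fully substituted C9 is slow, so the allylcopper may shift to C1 and deliver methyl there, or the activated ester may ionise and eliminate to a diene. The fallback abandons the leaving group and uses the carbonyl group to direct the methyl. It sets out from 16, which is oxidised with DMP (1,1,1-triacetoxy-1,1-dihydro-1,2-benziodoxol-3(1H)-one) to the bicyclic enone F1. Conjugate addition of Me2CuLi (THF, −40 → 0 °C) should occur anti to the C8 methyl, and trapping of the enolate with PhNTf2 gives the enol triflate F2, in which the C1=C10 position is already fixed. Reduction of the triflate with Pd(OAc)2/PPh3, Bu3N and HCO2H in DMF at 60 °C returns to the route at 18.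

**Step 8.** The most likely failure is poor facial selectivity in the ring closure, since the preference for the 1α alcohol rests only on allylic strain in a chair-like transition state; protodemetalation of the hindered alkenylchromium species is a second risk. The fallback makes both epimers converge instead of relying on one: starting from 15, any 1β alcohol F3 formed is esterified with inversion under Mitsunobu conditions (pyridine-2-carboxylic acid, PPh3, DIAD, toluene, 0 °C). This gives 17, the same ester that 16 gives with retention in step 9.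

**Step 6.** The most likely failure is competing 1,2-reduction of the ketone (or slow reduction of the ester) and incomplete O-sulfonylation of the crowded enolate in the presence of the borane. The fallback separates the two events and uses a neutral metal-catalysed 1,4-hydride transfer. From 12, hydrosilylation with Et3SiH and RhCl(PPh3)3 (2 mol %) in benzene at 50 °C gives the regiodefined triethylsilyl enol ether F4. CsF and PhNTf2 in DME then convert it into 14.

**Step 14.** The most likely failure is migration of the acyl group from the secondary to a primary oxygen during desilylation or purification. The fallback replaces the silyl ethers by a cyclic acetal that is removed as a borate. From 19, esterification (DCC, DMAP) with commercial cis-2-phenyl-1,3-dioxan-5-ol gives the benzylidene-protected ester F5. Heating with B(OH)3 in trimethyl borate at about 90 °C exchanges the acetal for a cyclic borate of the 1,3-diol, which cannot accept the acyl group, and brief treatment with water releases 23.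

## Further compounds

F1 | step 10 | methyl (3R)-3-methyl-5-[(2R,4aS)-2,5,5-trimethyl-8-oxo-2,3,4,4a,5,6,7,8-octahydronaphthalen-1-yl]pentanoate | C[C@@H]1CC[C@H]2C(C)(C)CCC(=O)C2=C1CC[C@@H](C)CC(=O)OC
F2 | step 10 | methyl (3R)-3-methyl-5-{(1R,2R,4aS)-1,2,5,5-tetramethyl-8-[(trifluoromethanesulfonyl)oxy]-1,2,3,4,4a,5,6,7-octahydronaphthalen-1-yl}pentanoate | C[C@@H]1CC[C@H]2C(C)(C)CCC(OS(=O)(=O)C(F)(F)F)=C2[C@]1(C)CC[C@@H](C)CC(=O)OC
F3 | step 8 | methyl (3R)-5-[(2R,4aS,8R)-8-hydroxy-2,5,5-trimethyl-2,3,4,4a,5,6,7,8-octahydronaphthalen-1-yl]-3-methylpentanoate | C[C@@H]1CC[C@H]2C(C)(C)CC[C@@H](O)C2=C1CC[C@@H](C)CC(=O)OC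
F4 | step 6 | methyl (3R)-5-{(3S,6R)-3-[4-(1,3-dioxolan-2-yl)-2-methylbutan-2-yl]-6-methyl-2-[(triethylsilyl)oxy]cyclohex-1-en-1-yl}-3-methylpentanoate | C[C@@H]1CC[C@@H](C(C)(C)CCC2OCCO2)C(O[Si](CC)(CC)CC)=C1CC[C@@H](C)CC(=O)OC
F5 | step 14 | cis-2-phenyl-1,3-dioxan-5-yl (3R)-3-methyl-5-[(1R,2R,4aS)-1,2,5,5-tetramethyl-1,2,3,4,4a,5,6,7-octahydronaphthalen-1-yl]pentanoate | C[C@@H]1CC[C@H]2C(C)(C)CCC=C2[C@]1(C)CC[C@@H](C)CC(=O)O[C@H]3CO[C@@H](c4ccccc4)OC3
A1 | alternative 1 | (4aS)-1,5,5-trimethyl-4,4a,5,6,7,8-hexahydronaphthalen-2(3H)-one | O=C1CC[C@H]2C(C)(C)CCCC2=C1C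
A2 | alternative 1 | methyl (3R)-3-methyl-5-[(1S,4aS)-1,5,5-trimethyl-2-oxo-1,2,3,4,4a,5,6,7-octahydronaphthalen-1-yl]pentanoate | O=C1CC[C@H]2C(C)(C)CCC=C2[C@]1(C)CC[C@@H](C)CC(=O)OC
A3 | alternative 1 | methyl (3S)-5-iodo-3-methylpentanoate | C[C@@H](CC(=O)OC)CCI
A4 | alternative 2 | (1S,4aS,7R)-4,4,7,8-tetramethyl-1,2,3,4,4a,5,6,7-octahydronaphthalen-1-ol | C[C@@H]1CC[C@H]2C(C)(C)CC[C@H](O)C2=C1C
A5 | alternative 2 | ethyl 2-[(1R,2R,4aS)-1,2,5,5-tetramethyl-1,2,3,4,4a,5,6,7-octahydronaphthalen-1-yl]acetate | C[C@@H]1CC[C@H]2C(C)(C)CCC=C2[C@]1(C)CC(=O)OCC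
A6 | alternative 3 | methyl (3R,6E,12E,14Z)-3,6,11,11-tetramethyl-8-oxohexadeca-6,12,14-trienoate | C/C=C\C=C\C(C)(C)CCC(=O)/C=C(\C)CC[C@@H](C)CC(=O)OC
A7 | alternative 3 | methyl (3R)-3-methyl-5-[(1R,2R,4aR,8aR)-1,2,5,5-tetramethyl-8-oxo-1,2,4a,5,6,7,8,8a-octahydronaphthalen-1-yl]pentanoate | C[C@@H]1C=C[C@H]2C(C)(C)CCC(=O)[C@H]2[C@]1(C)CC[C@@H](C)CC(=O)OC
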